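**Plan**

1. Labels follow the diterpene chain: C1 (CH2OH), C2=C3, C6=C7 (C7 bears C20H2OAc), C8–C10, C11 (CHMe), C12 (ring CH–O), C13 (ring CH2), C14 (CHOH), C15 (CMe2). The oxolane is O–C12–C13–C14–C15.
2. Retrosynthesis: C7–C8 by B-alkyl Suzuki coupling (oxolane fragment A + bromodiene fragment B); C9–C10 by vinyl coupling at C10; ring bond C12–C13 together with C11–H by a tin hydride radical cyclization; C6=C7 by a bromo-Horner–Wadsworth–Emmons olefination of a geraniol-derived aldehyde.
3. Enabling feature: the ring oxygen sits on C12, whose neighbour C11 carries CH3 and C10. O–C12–C11(CH3)–C10 is therefore a masked β-alkoxymethacrylate, and ring CH2 C13 next to carbinol C14 is a masked primary radical (iodide of a 1,2-diol).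
4. Forward: (R)-glycerate acetonide → tertiary alcohol → iodo silyl ether → methacrylate on the C15 oxygen → 5-exo cyclization closes the oxolane → ester to pentenyl chain → Suzuki union with fragment B → acetylation → desilylation.
5. Stereochemistry: C14 from the chiral pool; C12 from C14 in the ring closure (2,4-trans); C11 from C12 by anti hydrogen atom transfer to the exocyclic ester radical; C6=C7 from the E-bromoacrylate and a stereoretentive coupling; C2=C3 from geraniol.

Key step: step 7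

Remark: 8 is drawn as the E isomer; any Z isomer from step 6 is carried along, because both give the same C11 radical in step 7.

**Step 1**
Reactants: 1 methyl (4R)-2,2-dimethyl-1,3-dioxolane-4-carboxylate
Product: 2 2-[(4R)-2,2-dimethyl-1,3-dioxolan-4-yl]propan-2-ol
Conditions: MeMgBr (3 equiv), THF, 0 °C → rt; aq. NH4Cl
Reagents that add atoms: methylmagnesium bromide C[Mg]Br
Why: Twofold Grignard addition to the ester should give the tertiary carbinol (future C15) without touching the acetal-protected stereocenter (future C14).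

**Step 2**
Reactants: 2 2-[(4R)-2,2-dimethyl-1,3-dioxolan-4-yl]propan-2-ol
Product: 3 (2R)-3-methylbutane-1,2,3-triol
Conditions: AcOH/H2O (4:1), 45 °C
Reagents that add atoms: none
Why: Acid hydrolysis of the isopropylidene acetal, done before the acid-sensitive vinylogous carbonate is present; no stereocenter is involved.

**Step 3**
Reactants: 3 (2R)-3-methylbutane-1,2,3-triol
Product: 4 (2S)-1-iodo-3-methylbutane-2,3-diol
Conditions: I2, PPh3, imidazole, THF/MeCN, 0 °C
Reagents that add atoms: iodine II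
Why: Appel-type iodination should take only the primary hydroxyl (C13), the neopentyl-type secondary and the tertiary hydroxyl being too hindered; C14 keeps its configuration (the descriptor changes by priority only).

**Step 4**
Reactants: 4 (2S)-1-iodo-3-methylbutane-2,3-diol
Product: 5 (3S)-3-[(tert-butyldimethylsilyl)oxy]-4-iodo-2-methylbutan-2-ol
Conditions: TBSOTf (1.05 equiv), 2,6-lutidine, CH2Cl2, −78 °C
Reagents that add atoms: tert-butyldimethylsilyl triflate CC(C)(C)[Si](C)(C)OS(=O)(=O)C(F)(F)F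
Why: Silyl ether formation with a silyl triflate at low temperature should discriminate the secondary from the tertiary hydroxyl, so no free C14 hydroxyl is left to add to the later acrylate.

**Step 5**
Reactants: 5 (3S)-3-[(tert-butyldimethylsilyl)oxy]-4-iodo-2-methylbutan-2-ol
Product: 6 (3S)-3-[(tert-butyldimethylsilyl)oxy]-4-iodo-2-methylbutan-2-yl formate
Conditions: HCO2H/Ac2O (premixed), pyridine, DMAP (cat.), CH2Cl2, 0 °C → rt
Reagents that add atoms: acetic formic anhydride CC(=O)OC=O (from formic acid O=CO and acetic anhydride CC(=O)OC(C)=O)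
Why: O-Formylation (acylation) with the mixed anhydride, whose small formyl group is transferred even to hindered tertiary alcohols.

**Step 6**
Reactants: 6 (3S)-3-[(tert-butyldimethylsilyl)oxy]-4-iodo-2-methylbutan-2-yl formate; 7 methyl 2-(triphenyl-λ5-phosphanylidene)propanoate
Product: 8 methyl (2E)-3-{[(3S)-3-[(tert-butyldimethylsilyl)oxy]-4-iodo-2-methylbutan-2-yl]oxy}-2-methylprop-2-enoate
Conditions: 7 (3 equiv), toluene, 110 °C
Reagents that add atoms: none
Why: Wittig olefination of a formate ester by a stabilized ylide should give the β-alkoxymethacrylate (vinylogous carbonate) on the tertiary oxygen, mainly E; the β-branched iodide should be too hindered to alkylate the ylide.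

**Step 7**
Reactants: 8 methyl (2E)-3-{[(3S)-3-[(tert-butyldimethylsilyl)oxy]-4-iodo-2-methylbutan-2-yl]oxy}-2-methylprop-2-enoate
Product: 9 methyl (2S)-2-[(2S,4R)-4-[(tert-butyldimethylsilyl)oxy]-5,5-dimethyloxolan-2-yl]propanoate
Conditions: n-Bu3SnH (1.3 equiv, slow addition), Et3B (0.2 equiv), air, toluene, −78 °C
Reagents that add atoms: none
Why: Et3B/O2 gives Bu3Sn•, which abstracts iodine from C13; the primary radical adds to C12, the oxygen-bearing β-carbon of the vinylogous carbonate, and the resulting tertiary ester-stabilized C11 radical takes a hydrogen atom from n-Bu3SnH, so one operation forms the C12–C13 bond and both new stereocenters. The closest known reaction type is the tin hydride mediated radical cyclization of β-alkoxyacrylates and β-alkoxymethacrylates to 2-(oxolan-2-yl)acetates and -propanoates. The oxolane closes in the 5-exo-trig mode. C12 is set by the C14 silyloxy group, which should lie pseudo-equatorial in the chair-like transition state and so place the side chain trans to it; C11 is set by the new C12 center through the exocyclic effect, since with the C12–H bond near the ester plane (allylic strain) the stannane approaches anti to ring carbon C13, which gives the anti C11/C12 pair of the target. The step needs ring closure to outrun direct reduction of the primary radical, which the activated acceptor, the low stannane concentration and the low temperature should secure, and it is convergent for E and Z acceptor because both give the same C11 radical. The 1,3-induction from C14 is the least secure element, and any C12 epimer should be removed by chromatography here.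

**Step 8**
Reactants: 9 methyl (2S)-2-[(2S,4R)-4-[(tert-butyldimethylsilyl)oxy]-5,5-dimethyloxolan-2-yl]propanoate
Product: 10 (2R)-2-[(2S,4R)-4-[(tert-butyldimethylsilyl)oxy]-5,5-dimethyloxolan-2-yl]propan-1-ol
Conditions: LiAlH4, Et2O, 0 °C
Reagents that add atoms: none
Why: Hydride reduction of the ester to the primary alcohol (C10) should be faster than enolization, so C11 is not epimerized and the sensitive β-alkoxy aldehyde is never isolated.

**Step 9**
Reactants: 10 (2R)-2-[(2S,4R)-4-[(tert-butyldimethylsilyl)oxy]-5,5-dimethyloxolan-2-yl]propan-1-ol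
Product: 12 tert-butyl{[(3R,5S)-2,2-dimethyl-5-[(2R)-pent-4-en-2-yl]oxolan-3-yl]oxy}dimethylsilane, via primary triflate 11 (not isolated)
Conditions: Tf2O, 2,6-lutidine, CH2Cl2, −78 °C; then CH2=CHMgBr, CuBr·SMe2 (10 mol %), THF, −78 → −20 °C
Reagents that add atoms: vinylmagnesium bromide C=C[Mg]Br
Why: Copper-catalysed cross-coupling of a primary alkyl triflate with a vinyl Grignard reagent (SN2 at C10) should add C9 and C8; the C11 stereocenter is β to the reacting carbon and untouched.

**Step 10**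
Reactants: 13 geraniol, (2E)-3,7-dimethylocta-2,6-dien-1-ol
Product: 14 tert-butyl{[(2E)-3,7-dimethylocta-2,6-dien-1-yl]oxy}diphenylsilane
Conditions: TBDPSCl, imidazole, DMF, rt
Reagents that add atoms: tert-butyldiphenylsilyl chloride CC(C)(C)[Si](Cl)(c1ccccc1)c1ccccc1
Why: Silyl ether formation protects the future C1 hydroxyl with a group that should survive the acidic cleavage in step 12.

**Step 11**
Reactants: 14 tert-butyl{[(2E)-3,7-dimethylocta-2,6-dien-1-yl]oxy}diphenylsilane
Product: 15 tert-butyl{[(2E)-5-(3,3-dimethyloxiran-2-yl)-3-methylpent-2-en-1-yl]oxy}diphenylsilane (racemic at the oxirane)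
Conditions: mCPBA (1.0 equiv), NaHCO3, CH2Cl2, −20 °C
Reagents that add atoms: 3-chloroperbenzoic acid OOC(=O)c1cccc(Cl)c1
Why: Prilezhaev epoxidation should prefer the remote, more electron-rich trisubstituted alkene over the one deactivated by the allylic oxygen; the oxirane stereocenter is lost in step 12.

**Step 12**
Reactants: 15 tert-butyl{[(2E)-5-(3,3-dimethyloxiran-2-yl)-3-methylpent-2-en-1-yl]oxy}diphenylsilane
Product: 17 (4E)-6-[(tert-butyldiphenylsilyl)oxy]-4-methylhex-4-enal, via vicinal diol 16 (not isolated)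
Conditions: H5IO6, THF/H2O, 0 °C
Reagents that add atoms: none
Why: Acid-catalysed epoxide hydrolysis followed in the same pot by periodate glycol cleavage (Malaprade reaction) should give the C6 aldehyde and acetone.

**Step 13**
Reactants: 18 ethyl 2-[bis(2,2,2-trifluoroethoxy)phosphoryl]acetate
Product: 19 ethyl 2-[bis(2,2,2-trifluoroethoxy)phosphoryl]-2-bromoacetate (racemic)
Conditions: NaH (1.0 equiv), THF, 0 °C; then inverse addition to Br2 (1.0 equiv), THF, −78 °C
Reagents that add atoms: bromine BrBr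
Why: Electrophilic α-bromination of the phosphonate-stabilized enolate; adding the enolate to the bromine should keep the more acidic product away from unreacted enolate and so limit dibromination.

**Step 14**
Reactants: 17 (4E)-6-[(tert-butyldiphenylsilyl)oxy]-4-methylhex-4-enal; 19 ethyl 2-[bis(2,2,2-trifluoroethoxy)phosphoryl]-2-bromoacetate
Product: 20 ethyl (2E,6E)-2-bromo-8-[(tert-butyldiphenylsilyl)oxy]-6-methylocta-2,6-dienoate
Conditions: 19, t-BuOK, 18-crown-6, THF, −78 °C; then 17
Reagents that add atoms: none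
Why: Horner–Wadsworth–Emmons olefination with the bis(trifluoroethyl) bromophosphonoacetate should give the (E)-α-bromoacrylate, in which the ester (future C20) is cis and the bromine trans to the C5 chain.

**Step 15**
Reactants: 20 ethyl (2E,6E)-2-bromo-8-[(tert-butyldiphenylsilyl)oxy]-6-methylocta-2,6-dienoate
Product: 21 (2E,6E)-2-bromo-8-[(tert-butyldiphenylsilyl)oxy]-6-methylocta-2,6-dien-1-ol
Conditions: i-Bu2AlH (2.5 equiv), CH2Cl2, −78 °C
Reagents that add atoms: none
Why: 1,2-Reduction of the enoate by the aluminium hydride should give the allylic alcohol with the alkene geometry and the C–Br bond intact.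

**Step 16**
Reactants: 12 tert-butyl{[(3R,5S)-2,2-dimethyl-5-[(2R)-pent-4-en-2-yl]oxolan-3-yl]oxy}dimethylsilane; 21 (2E,6E)-2-bromo-8-[(tert-butyldiphenylsilyl)oxy]-6-methylocta-2,6-dien-1-ol
Product: 23 (2Z,6E)-2-{(4R)-4-[(2S,4R)-4-[(tert-butyldimethylsilyl)oxy]-5,5-dimethyloxolan-2-yl]pentyl}-8-[(tert-butyldiphenylsilyl)oxy]-6-methylocta-2,6-dien-1-ol, via B-alkyl borane 22 (not isolated)
Conditions: 9-BBN, THF, rt; then 21, Pd(dppf)Cl2 (5 mol %), AsPh3, Cs2CO3, DMF/H2O, 50 °C
Reagents that add atoms: none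
Why: Anti-Markovnikov hydroboration places boron on C8, and the B-alkyl Suzuki–Miyaura coupling with the alkenyl bromide should proceed with retention, so C8 ends trans and C20 cis to C5.

**Step 17**
Reactants: 23 (2Z,6E)-2-{(4R)-4-[(2S,4R)-4-[(tert-butyldimethylsilyl)oxy]-5,5-dimethyloxolan-2-yl]pentyl}-8-[(tert-butyldiphenylsilyl)oxy]-6-methylocta-2,6-dien-1-ol
Product: 24 (2Z,6E)-2-{(4R)-4-[(2S,4R)-4-[(tert-butyldimethylsilyl)oxy]-5,5-dimethyloxolan-2-yl]pentyl}-8-[(tert-butyldiphenylsilyl)oxy]-6-methylocta-2,6-dien-1-yl acetate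
Conditions: Ac2O, pyridine, DMAP (cat.), CH2Cl2, 0 °C
Reagents that add atoms: acetic anhydride CC(=O)OC(C)=O
Why: Acetylation of the only free hydroxyl (C20), the C1 and C14 hydroxyls being silylated.

**Step 18**
Reactants: 24 (2Z,6E)-2-{(4R)-4-[(2S,4R)-4-[(tert-butyldimethylsilyl)oxy]-5,5-dimethyloxolan-2-yl]pentyl}-8-[(tert-butyldiphenylsilyl)oxy]-6-methylocta-2,6-dien-1-yl acetate
Product: 25 (2Z,6E)-2-{(4R)-4-[(2S,4R)-4-hydroxy-5,5-dimethyloxolan-2-yl]pentyl}-8-hydroxy-6-methylocta-2,6-dien-1-yl acetate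
Conditions: HF·pyridine, pyridine, THF, 0 °C → rt
Reagents that add atoms: none
Why: Fluoride-mediated desilylation should remove both silyl ethers, while the buffered acidic medium leaves the allylic acetate in place and unmigrated.

**Compound list**

1 | methyl (4R)-2,2-dimethyl-1,3-dioxolane-4-carboxylate | COC(=O)[C@H]1COC(C)(C)O1 | starting material
2 | 2-[(4R)-2,2-dimethyl-1,3-dioxolan-4-yl]propan-2-ol | CC(C)(O)[C@H]1COC(C)(C)O1 | intermediate
3 | (2R)-3-methylbutane-1,2,3-triol | CC(C)(O)[C@H](O)CO | intermediate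
4 | (2S)-1-iodo-3-methylbutane-2,3-diol | CC(C)(O)[C@H](O)CI | intermediate
5 | (3S)-3-[(tert-butyldimethylsilyl)oxy]-4-iodo-2-methylbutan-2-ol | CC(C)(O)[C@H](O[Si](C)(C)C(C)(C)C)CI | intermediate
6 | (3S)-3-[(tert-butyldimethylsilyl)oxy]-4-iodo-2-methylbutan-2-yl formate | O=COC(C)(C)[C@H](O[Si](C)(C)C(C)(C)C)CI | intermediate
7 | methyl 2-(triphenyl-λ5-phosphanylidene)propanoate | COC(=O)C(C)=P(c1ccccc1)(c1ccccc1)c1ccccc1 | starting material
8 | methyl (2E)-3-{[(3S)-3-[(tert-butyldimethylsilyl)oxy]-4-iodo-2-methylbutan-2-yl]oxy}-2-methylprop-2-enoate | COC(=O)/C(C)=C/OC(C)(C)[C@H](O[Si](C)(C)C(C)(C)C)CI | intermediate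
9 | methyl (2S)-2-[(2S,4R)-4-[(tert-butyldimethylsilyl)oxy]-5,5-dimethyloxolan-2-yl]propanoate | COC(=O)[C@@H](C)[C@@H]1C[C@@H](O[Si](C)(C)C(C)(C)C)C(C)(C)O1 | intermediate
10 | (2R)-2-[(2S,4R)-4-[(tert-butyldimethylsilyl)oxy]-5,5-dimethyloxolan-2-yl]propan-1-ol | OC[C@@H](C)[C@@H]1C[C@@H](O[Si](C)(C)C(C)(C)C)C(C)(C)O1 | intermediate
11 | (2R)-2-[(2S,4R)-4-[(tert-butyldimethylsilyl)oxy]-5,5-dimethyloxolan-2-yl]propyl trifluoromethanesulfonate | FC(F)(F)S(=O)(=O)OC[C@@H](C)[C@@H]1C[C@@H](O[Si](C)(C)C(C)(C)C)C(C)(C)O1 | intermediate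
12 | tert-butyl{[(3R,5S)-2,2-dimethyl-5-[(2R)-pent-4-en-2-yl]oxolan-3-yl]oxy}dimethylsilane | C=CC[C@@H](C)[C@@H]1C[C@@H](O[Si](C)(C)C(C)(C)C)C(C)(C)O1 | intermediate
13 | geraniol, (2E)-3,7-dimethylocta-2,6-dien-1-ol | CC(C)=CCC/C(C)=C/CO | starting material
14 | tert-butyl{[(2E)-3,7-dimethylocta-2,6-dien-1-yl]oxy}diphenylsilane | CC(C)=CCC/C(C)=C/CO[Si](c1ccccc1)(c1ccccc1)C(C)(C)C | intermediate
15 | tert-butyl{[(2E)-5-(3,3-dimethyloxiran-2-yl)-3-methylpent-2-en-1-yl]oxy}diphenylsilane (racemic) | CC1(C)OC1CC/C(C)=C/CO[Si](c1ccccc1)(c1ccccc1)C(C)(C)C | intermediate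
16 | (6E)-8-[(tert-butyldiphenylsilyl)oxy]-2,6-dimethyloct-6-ene-2,3-diol (racemic) | CC(C)(O)C(O)CC/C(C)=C/CO[Si](c1ccccc1)(c1ccccc1)C(C)(C)C | intermediate
17 | (4E)-6-[(tert-butyldiphenylsilyl)oxy]-4-methylhex-4-enal | O=CCC/C(C)=C/CO[Si](c1ccccc1)(c1ccccc1)C(C)(C)C | intermediate
18 | ethyl 2-[bis(2,2,2-trifluoroethoxy)phosphoryl]acetate | CCOC(=O)CP(=O)(OCC(F)(F)F)OCC(F)(F)F | starting material
19 | ethyl 2-[bis(2,2,2-trifluoroethoxy)phosphoryl]-2-bromoacetate (racemic) | CCOC(=O)C(Br)P(=O)(OCC(F)(F)F)OCC(F)(F)F | intermediate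
20 | ethyl (2E,6E)-2-bromo-8-[(tert-butyldiphenylsilyl)oxy]-6-methylocta-2,6-dienoate | CCOC(=O)/C(Br)=C\CC/C(C)=C/CO[Si](c1ccccc1)(c1ccccc1)C(C)(C)C | intermediate
21 | (2E,6E)-2-bromo-8-[(tert-butyldiphenylsilyl)oxy]-6-methylocta-2,6-dien-1-ol | OC/C(Br)=C\CC/C(C)=C/CO[Si](c1ccccc1)(c1ccccc1)C(C)(C)C | intermediate
22 | 9-{(4R)-4-[(2S,4R)-4-[(tert-butyldimethylsilyl)oxy]-5,5-dimethyloxolan-2-yl]pentyl}-9-borabicyclo[3.3.1]nonane | C1CCC2CCCC1B2CCC[C@@H](C)[C@@H]1C[C@@H](O[Si](C)(C)C(C)(C)C)C(C)(C)O1 | intermediate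
23 | (2Z,6E)-2-{(4R)-4-[(2S,4R)-4-[(tert-butyldimethylsilyl)oxy]-5,5-dimethyloxolan-2-yl]pentyl}-8-[(tert-butyldiphenylsilyl)oxy]-6-methylocta-2,6-dien-1-ol | OC/C(=C\CC/C(C)=C/CO[Si](c1ccccc1)(c1ccccc1)C(C)(C)C)CCC[C@@H](C)[C@@H]1C[C@@H](O[Si](C)(C)C(C)(C)C)C(C)(C)O1 | intermediate
24 | (2Z,6E)-2-{(4R)-4-[(2S,4R)-4-[(tert-butyldimethylsilyl)oxy]-5,5-dimethyloxolan-2-yl]pentyl}-8-[(tert-butyldiphenylsilyl)oxy]-6-methylocta-2,6-dien-1-yl acetate | CC(=O)OC/C(=C\CC/C(C)=C/CO[Si](c1ccccc1)(c1ccccc1)C(C)(C)C)CCC[C@@H](C)[C@@H]1C[C@@H](O[Si](C)(C)C(C)(C)C)C(C)(C)O1 | intermediate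
25 | (2Z,6E)-2-{(4R)-4-[(2S,4R)-4-hydroxy-5,5-dimethyloxolan-2-yl]pentyl}-8-hydroxy-6-methylocta-2,6-dien-1-yl acetate | CC(=O)OC/C(=C\CC/C(C)=C/CO)CCC[C@@H](C)[C@@H]1C[C@@H](O)C(C)(C)O1 | target

**Step count**

Total: 18 steps. Longest linear sequence: 12 steps (steps 1–9 and 16–18).

**Steps most likely to fail**

Step 7. The facial selectivity at C12 may be poor: the 1,3-induction from C14 could be low, or it could favour the 2,4-cis ring, because a pseudo-axial silyloxy group next to the ring oxygen has no syn-axial partner and avoids one gauche contact with the C15 methyl groups. The fallback sets out from 4 and comes back at 9; it uses the opposite C14 configuration as a disposable control element and resets it after ring closure. Dess–Martin oxidation of 4 should give 3-hydroxy-1-iodo-3-methylbutan-2-one F1, and Corey–Bakshi–Shibata reduction with Me-CBS (antipode chosen for the 2R alcohol) and BH3·SMe2 should give (2R)-1-iodo-3-methylbutane-2,3-diol F2. The operations of steps 4, 5 and 6 would then lead through (3R)-3-[(tert-butyldimethylsilyl)oxy]-4-iodo-2-methylbutan-2-ol F3 and (3R)-3-[(tert-butyldimethylsilyl)oxy]-4-iodo-2-methylbutan-2-yl formate F4 to methyl (2E)-3-{[(3R)-3-[(tert-butyldimethylsilyl)oxy]-4-iodo-2-methylbutan-2-yl]oxy}-2-methylprop-2-enoate F5. The tin hydride cyclization would then close the 2,4-cis ring with C12 and C11 as in 9, giving methyl (2S)-2-[(2S,4S)-4-[(tert-butyldimethylsilyl)oxy]-5,5-dimethyloxolan-2-yl]propanoate F6. TBAF would free methyl (2S)-2-[(2S,4S)-4-hydroxy-5,5-dimethyloxolan-2-yl]propanoate F7, and Dess–Martin oxidation would give methyl (2S)-2-[(2S)-5,5-dimethyl-4-oxooxolan-2-yl]propanoate F8. Reduction with (S)-Me-CBS and catecholborane should set C14 by reagent control (quaternary C15 as the large group) to give methyl (2S)-2-[(2S,4R)-4-hydroxy-5,5-dimethyloxolan-2-yl]propanoate F9, and TBSOTf with 2,6-lutidine returns to 9.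

Step 6. The olefination of the hindered tertiary formate may be slow, and at 110 °C the ylide may be alkylated by the iodide or the formate may decompose. The fallback sets out from 5 and comes back at 8; it builds the vinylogous carbonate by conjugate addition and adds the α-methyl group afterwards. PMe3-catalysed addition of 5 to methyl propiolate should give methyl (2E)-3-{[(3S)-3-[(tert-butyldimethylsilyl)oxy]-4-iodo-2-methylbutan-2-yl]oxy}prop-2-enoate F10. N-Iodosuccinimide in AcOH/CH2Cl2 followed by Et3N should give methyl (2Z)-3-{[(3S)-3-[(tert-butyldimethylsilyl)oxy]-4-iodo-2-methylbutan-2-yl]oxy}-2-iodoprop-2-enoate F11. Negishi coupling with MeZnCl and Pd(PPh3)4, which should insert into the alkenyl iodide well before the alkyl iodide, then gives 8 with retention.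

Step 9. The triflate may ionize or eliminate before it is displaced, and substitution at the β-branched carbon may be slow. The fallback sets out from 10 and comes back at 12; it reverses the polarity at C10. Appel-type iodination (I2, PPh3, imidazole) should give tert-butyl{[(3R,5S)-5-[(2S)-1-iodopropan-2-yl]-2,2-dimethyloxolan-3-yl]oxy}dimethylsilane F12. Zinc insertion (Zn dust, LiCl, THF) should give {(2S)-2-[(2S,4R)-4-[(tert-butyldimethylsilyl)oxy]-5,5-dimethyloxolan-2-yl]propyl}zinc iodide F13, and Negishi coupling with vinyl bromide and Pd(PPh3)4 gives 12.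

**Further compounds**

F1 | step 7 | 3-hydroxy-1-iodo-3-methylbutan-2-one | CC(C)(O)C(=O)CI
F2 | step 7 | (2R)-1-iodo-3-methylbutane-2,3-diol | CC(C)(O)[C@@H](O)CI
F3 | step 7 | (3R)-3-[(tert-butyldimethylsilyl)oxy]-4-iodo-2-methylbutan-2-ol | CC(C)(O)[C@@H](O[Si](C)(C)C(C)(C)C)CI
F4 | step 7 | (3R)-3-[(tert-butyldimethylsilyl)oxy]-4-iodo-2-methylbutan-2-yl formate | O=COC(C)(C)[C@@H](O[Si](C)(C)C(C)(C)C)CI
F5 | step 7 | methyl (2E)-3-{[(3R)-3-[(tert-butyldimethylsilyl)oxy]-4-iodo-2-methylbutan-2-yl]oxy}-2-methylprop-2-enoate | COC(=O)/C(C)=C/OC(C)(C)[C@@H](O[Si](C)(C)C(C)(C)C)CI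
F6 | step 7 | methyl (2S)-2-[(2S,4S)-4-[(tert-butyldimethylsilyl)oxy]-5,5-dimethyloxolan-2-yl]propanoate | COC(=O)[C@@H](C)[C@@H]1C[C@H](O[Si](C)(C)C(C)(C)C)C(C)(C)O1
F7 | step 7 | methyl (2S)-2-[(2S,4S)-4-hydroxy-5,5-dimethyloxolan-2-yl]propanoate | COC(=O)[C@@H](C)[C@@H]1C[C@H](O)C(C)(C)O1
F8 | step 7 | methyl (2S)-2-[(2S)-5,5-dimethyl-4-oxooxolan-2-yl]propanoate | COC(=O)[C@@H](C)[C@@H]1CC(=O)C(C)(C)O1
F9 | step 7 | methyl (2S)-2-[(2S,4R)-4-hydroxy-5,5-dimethyloxolan-2-yl]propanoate | COC(=O)[C@@H](C)[C@@H]1C[C@@H](O)C(C)(C)O1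
F10 | step 6 | methyl (2E)-3-{[(3S)-3-[(tert-butyldimethylsilyl)oxy]-4-iodo-2-methylbutan-2-yl]oxy}prop-2-enoate | COC(=O)/C=C/OC(C)(C)[C@H](O[Si](C)(C)C(C)(C)C)CI
F11 | step 6 | methyl (2Z)-3-{[(3S)-3-[(tert-butyldimethylsilyl)oxy]-4-iodo-2-methylbutan-2-yl]oxy}-2-iodoprop-2-enoate | COC(=O)/C(I)=C/OC(C)(C)[C@H](O[Si](C)(C)C(C)(C)C)CI
F12 | step 9 | tert-butyl{[(3R,5S)-5-[(2S)-1-iodopropan-2-yl]-2,2-dimethyloxolan-3-yl]oxy}dimethylsilane | IC[C@@H](C)[C@@H]1C[C@@H](O[Si](C)(C)C(C)(C)C)C(C)(C)O1
F13 | step 9 | {(2S)-2-[(2S,4R)-4-[(tert-butyldimethylsilyl)oxy]-5,5-dimethyloxolan-2-yl]propyl}zinc iodide | I[Zn]C[C@@H](C)[C@@H]1C[C@@H](O[Si](C)(C)C(C)(C)C)C(C)(C)O1
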